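**Retrosynthetic overview** (side chain numbered C1' benzylic carbinol, C2' ester-bearing carbon, C3' tertiary carbinol)

1. The C3' tertiary carbinol is taken back to an isopropenyl group (Markovnikov hydration, last step). The side chain is then a homoallylic alcohol with the acyloxy group on its allylic carbon C2'.
2. C1'–C2' is cut as a carbonyl anti-(α-acyloxy)allylation: 6-formyl-7-methoxycoumarin plus the methacrolein acylal of (R)-2-methylbutanoic acid, joined by chiral iridium transfer-hydrogenation catalysis. This one step forms the bond, sets C1' and C2' (anti) and puts the ester on O2' only, so no protecting group and no selective acylation are needed.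
3. Enabling feature: the C1'(OH)–C2'(OCOR)–C3'(CH3)2(OH) triad on C6 of the benzene ring of the coumarin. C1' is an aryl carbinol carbon (a former aldehyde), C2' is an acetal-level carbon in the donor, and C3' with its two methyl groups is a hydrated 2-propenyl carbon.
4. The aldehyde comes from 6-bromo-7-methoxycoumarin by Pd formylation. The only ring formed is the pyran-2-one ring, closed first by Wittig olefination/lactonisation of 5-bromo-2-hydroxy-4-methoxybenzaldehyde. The acyl stereocentre comes from (R)-2-methylbutanoic acid, the configuration written in the target SMILES.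

Key step: step 5

Assumption (sense of induction): the (S)-SEGPHOS-modified iridium catalyst is taken to attack the aldehyde face that gives the (1'R) carbinol, by analogy with related SEGPHOS–iridium allylations of aryl aldehydes; if the first run shows the opposite sense, (R)-SEGPHOS is used and nothing else changes.

**Step 1**
Reactants: 1 5-bromo-2-hydroxy-4-methoxybenzaldehyde
Product: 3 6-bromo-7-methoxy-2H-chromen-2-one, via o-hydroxycinnamate ester 2 (not isolated)
Conditions: Ph3P=CHCO2Et (1.2 equiv), N,N-diethylaniline, reflux (ca. 215 °C); 1 M HCl wash
Reagents that add atoms: ethyl (triphenylphosphoranylidene)acetate, CCOC(=O)C=P(c1ccccc1)(c1ccccc1)c1ccccc1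
Why: Wittig olefination with the stabilised ylide gives the (E)-o-hydroxycinnamate 2, which at this temperature isomerises about the C=C bond and lactonises with loss of ethanol (a standard one-pot coumarin annulation), tolerating the aryl bromide and fixing Br at C6 and OMe at C7.

**Step 2**
Reactants: 3 6-bromo-7-methoxy-2H-chromen-2-one
Product: 4 7-methoxy-2-oxo-2H-chromene-6-carbaldehyde
Conditions: Pd(OAc)2 (1 mol %), n-BuPAd2 (3 mol %), TMEDA (1 equiv), CO/H2 (1:1, 5 bar), toluene, 100 °C
Reagents that add atoms: carbon monoxide, [C-]#[O+]
Why: Palladium-catalysed reductive carbonylation (formylation) of an aryl bromide by oxidative addition, CO insertion and hydrogenolysis of the acyl–Pd species, under which the lactone and its electron-poor C3=C4 bond should be inert.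

**Step 3**
Reactants: 5 (R)-2-methylbutanoic acid (2 equiv)
Product: 7 (R)-2-methylbutanoic anhydride, via O-acylisourea 6 (not isolated)
Conditions: DCC (0.5 equiv per acid), CH2Cl2, 0 °C to rt; filtration
Reagents that add atoms: none
Why: Carbodiimide dehydration of a carboxylic acid to its symmetrical anhydride through the O-acylisourea, run without amine base so that the α-stereocentre taken from the chiral pool is not epimerised.

**Step 4**
Reactants: 7 (R)-2-methylbutanoic anhydride, 8 methacrolein
Product: 9 2-methylprop-2-ene-1,1-diyl bis[(R)-2-methylbutanoate]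
Conditions: H2SO4 (1 mol %), BHT (trace), CH2Cl2, 0 °C to rt
Reagents that add atoms: none
Why: Acid-catalysed 1,2-addition of an anhydride to an enal (acylal formation), well known for acrolein-type aldehydes; the acetal carbon carries two identical acyloxy groups and is no stereocentre.

**Step 5**
Reactants: 4 7-methoxy-2-oxo-2H-chromene-6-carbaldehyde, 9 2-methylprop-2-ene-1,1-diyl bis[(R)-2-methylbutanoate] (2 equiv)
Product: 10 (1R,2S)-1-hydroxy-1-(7-methoxy-2-oxo-2H-chromen-6-yl)-3-methylbut-3-en-2-yl (2R)-2-methylbutanoate
Conditions: [Ir(cod)Cl]2 (2.5 mol %), (S)-SEGPHOS (5 mol %), 4-cyano-3-nitrobenzoic acid (10 mol %), Cs2CO3 (20 mol %), i-PrOH (2 equiv), THF, 90 °C, sealed tube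
Reagents that add atoms: none
Why: The ortho-cyclometalated iridium C,O-benzoate formed in situ ionises one acyloxy group of 9 to a 1-acyloxy-2-methyl-π-allyliridium(III) species, whose (E)-σ-allyl form adds to the aldehyde carbon of 4 through a closed six-membered chair transition state with allylic transposition, so the new C–C bond is made at the acyloxy-bearing carbon; isopropanol then releases the product alkoxide and is dehydrogenated to acetone, returning iridium to the cycle. The closest known reaction type is the iridium-catalysed transfer-hydrogenative anti-(α-acyloxy)allylation of aldehydes with acrolein-derived allylic gem-dicarboxylates. No ring is closed. C1' is set by the SEGPHOS–iridium centre, which selects the aldehyde π-face, and C2' is set relative to C1' by the (E)-geometry of the enol-ester σ-allyl unit in the chair, which gives the anti arrangement; the (R)-acyl centre is a spectator. The step needs branched over linear coupling, anti over syn, no O2'→O1' acyl shift and no reduction of the lactone C3=C4 bond, which should be secured by the closed transition state, the preference of the acyloxy group for the syn position of the π-allyl, the merely catalytic weak base and the preference of the Ir–H for aldehydes. Because the acyl group is enantiopure, product from the minor facial approach is a diastereomer and should be removable by chromatography.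

**Step 6**
Reactants: 10 (1R,2S)-1-hydroxy-1-(7-methoxy-2-oxo-2H-chromen-6-yl)-3-methylbut-3-en-2-yl (2R)-2-methylbutanoate
Product: 12 (1R,2R)-1,3-dihydroxy-1-(7-methoxy-2-oxo-2H-chromen-6-yl)-3-methylbutan-2-yl (2R)-2-methylbutanoate, via tertiary hydroperoxide 11 (not isolated)
Conditions: Co(acac)2 (20 mol %), PhSiH3 (2 equiv), O2 (1 atm), THF, rt; then PPh3 (1.2 equiv), rt
Reagents that add atoms: dioxygen, O=O
Why: Mukaiyama hydration (cobalt hydride hydrogen-atom transfer) puts H on the terminal CH2 of the 1,1-disubstituted alkene, the tertiary radical is trapped by O2 and the peroxide is reduced to the tertiary alcohol under neutral conditions that should spare the O2' ester, the free benzylic OH and the less reactive conjugated C3=C4 bond; no stereocentre is formed or touched (the C2' descriptor changes from S to R only through the CIP priority change).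

**Compound list**

1 | 5-bromo-2-hydroxy-4-methoxybenzaldehyde | O=Cc1cc(Br)c(OC)cc1O | starting material
2 | ethyl (E)-3-(5-bromo-2-hydroxy-4-methoxyphenyl)acrylate | CCOC(=O)/C=C/c1cc(Br)c(OC)cc1O | intermediate (not isolated)
3 | 6-bromo-7-methoxy-2H-chromen-2-one | COc1cc2oc(=O)ccc2cc1Br | intermediate
4 | 7-methoxy-2-oxo-2H-chromene-6-carbaldehyde | COc1cc2oc(=O)ccc2cc1C=O | intermediate
5 | (R)-2-methylbutanoic acid | CC[C@@H](C)C(=O)O | starting material
6 | N,N'-dicyclohexyl-O-[(R)-2-methylbutanoyl]isourea | CC[C@@H](C)C(=O)OC(=NC1CCCCC1)NC1CCCCC1 | intermediate (not isolated)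
7 | (R)-2-methylbutanoic anhydride | CC[C@@H](C)C(=O)OC(=O)[C@H](C)CC | intermediate
8 | methacrolein | CC(=C)C=O | starting material
9 | 2-methylprop-2-ene-1,1-diyl bis[(R)-2-methylbutanoate] | C=C(C)C(OC(=O)[C@H](C)CC)OC(=O)[C@H](C)CC | intermediate
10 | (1R,2S)-1-hydroxy-1-(7-methoxy-2-oxo-2H-chromen-6-yl)-3-methylbut-3-en-2-yl (2R)-2-methylbutanoate | CC[C@@H](C)C(=O)O[C@H]([C@H](O)c1cc2ccc(=O)oc2cc1OC)C(C)=C | intermediate
11 | (1R,2R)-3-hydroperoxy-1-hydroxy-1-(7-methoxy-2-oxo-2H-chromen-6-yl)-3-methylbutan-2-yl (2R)-2-methylbutanoate | CC[C@@H](C)C(=O)O[C@H]([C@H](O)c1cc2ccc(=O)oc2cc1OC)C(C)(C)OO | intermediate (not isolated)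
12 | (1R,2R)-1,3-dihydroxy-1-(7-methoxy-2-oxo-2H-chromen-6-yl)-3-methylbutan-2-yl (2R)-2-methylbutanoate | CC[C@@H](C)C(=O)O[C@H]([C@H](O)c1cc2ccc(=O)oc2cc1OC)C(C)(C)O | target

**Total step count:** 6
**Longest linear sequence:** 4 steps (1, 2, 5, 6 or 3, 4, 5, 6)

**Steps most likely to fail**

Step 5. The 2-methyl group of the donor may slow ionisation of the acylal and may lower the syn preference of the acyloxy group in the π-allyl, so that σ-allyl geometry scrambles and anti selectivity erodes; facial control may also be poor, or the base may promote an O2'→O1' acyl shift. The fallback keeps the same bond construction but uses a stoichiometric allylchromium reagent and separates diastereomers. It sets out from 5, 8 and 4 and returns at 10. Acid 5 with PBr3 (neat, 0 °C to rt, distillation) should give (R)-2-methylbutanoyl bromide F1. 1,4-Addition of F1 to methacrolein 8 (cat. ZnCl2, CH2Cl2, −20 °C) should give 3-bromo-2-methylprop-1-en-1-yl (R)-2-methylbutanoate F2 as an E/Z mixture. Treating F2 and aldehyde 4 with CrCl2 (THF, rt) in a Nozaki–Hiyama-type addition should give the anti adducts whatever the bromide geometry, because the allylchromium species equilibrates and reacts through a chair transition state. This gives 10 together with its (1S,2R)-carbinol diastereomer F3, and the two differ as diastereomers owing to the enantiopure acyl group, so they should be separable by chromatography or preparative HPLC. At most half of the material ends up as 10.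

Step 6. Competing hydrogen-atom transfer to the C3=C4 bond of the lactone, or an acyl shift during peroxide reduction, may lower chemoselectivity. The fallback replaces the radical hydration by ionic halohydrin formation and radical dehalogenation. It sets out from 10 and returns at 12. N-Iodosuccinimide in MeCN/H2O at 0 °C should give the Markovnikov iodohydrin, (1R,2R)-1,3-dihydroxy-4-iodo-1-(7-methoxy-2-oxo-2H-chromen-6-yl)-3-methylbutan-2-yl (2R)-2-methylbutanoate F4, as a mixture of C3' epimers, with water in large excess expected to outcompete the ester carbonyl as nucleophile. Bu3SnH with AIBN (benzene, 80 °C) should then remove iodine, which also removes the C3' stereocentre and gives 12.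

Step 2. Hydrodebromination may compete with CO insertion, or the catalyst may be inhibited by the lactone. The fallback replaces carbonylation by vinylation and oxidative cleavage. It sets out from 3 and returns at 4. Suzuki–Miyaura coupling of 3 with potassium vinyltrifluoroborate (PdCl2(dppf), Cs2CO3, THF/H2O, 80 °C) should give 6-ethenyl-7-methoxy-2H-chromen-2-one F5. Lemieux–Johnson cleavage of F5 (K2OsO4·2H2O cat., NaIO4, 2,6-lutidine, dioxane/H2O, rt) should give 4, since the styrene-type vinyl group reacts far faster than the electron-poor C3=C4 bond.

**Further compounds**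

F1 | step 5 | (R)-2-methylbutanoyl bromide | CC[C@@H](C)C(=O)Br
F2 | step 5 | 3-bromo-2-methylprop-1-en-1-yl (R)-2-methylbutanoate (E/Z mixture) | CC[C@@H](C)C(=O)OC=C(C)CBr
F3 | step 5 | (1S,2R)-1-hydroxy-1-(7-methoxy-2-oxo-2H-chromen-6-yl)-3-methylbut-3-en-2-yl (2R)-2-methylbutanoate | CC[C@@H](C)C(=O)O[C@@H]([C@@H](O)c1cc2ccc(=O)oc2cc1OC)C(C)=C
F4 | step 6 | (1R,2R)-1,3-dihydroxy-4-iodo-1-(7-methoxy-2-oxo-2H-chromen-6-yl)-3-methylbutan-2-yl (2R)-2-methylbutanoate (C3' epimers) | CC[C@@H](C)C(=O)O[C@H]([C@H](O)c1cc2ccc(=O)oc2cc1OC)C(C)(O)CI
F5 | step 2 | 6-ethenyl-7-methoxy-2H-chromen-2-one | COc1cc2oc(=O)ccc2cc1C=C
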